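**Retrosynthetic overview**

1. Helenien ⇒ lutein + 2 palmitoyl chloride; lutein ⇒ β‑C15 aldehyde + C10 bis‑phosphonate + ε‑C15 hydroxy‑aldehyde by two HWE olefinations (C11=C12, then C11'=C12').
2. β‑C15 aldehyde ⇒ Stille coupling (C6–C7) of a (4R)‑cyclohexenyl triflate with a C5 stannyl dienal.
3. Triflate ⇒ key step: silylated 2,6‑dimethylhydroquinone is hydrogenated (dearomatised) to a meso ketone, whose symmetry is broken by chiral‑lithium‑amide deprotonation/methylation; this creates the gem‑dimethyl carbon and fixes C3 (R).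
4. ε‑C15 hydroxy‑aldehyde ⇒ (R)‑α‑ionone (C6' from the chiral pool) by HWE, allylic oxidation at C3', CBS reduction (C3' R) and DIBAL reduction.
5. Rings: none is built de novo. The β‑ring is the former arene of 2,6‑dimethylhydroquinone (first), the ε‑ring comes in with (R)‑α‑ionone (second), and the polyene is assembled last.

Assumption: (R)‑(+)‑α‑ionone of ≥98% ee (fermentation‑derived flavour grade), 2,6‑dimethylhydroquinone, (E)‑3‑methylpent‑2‑en‑4‑yn‑1‑ol and 2,7‑dimethylocta‑2,4,6‑trienedial are taken as commercially available.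

**Route**

Step 1
Reactants: 1 2,6-dimethylhydroquinone (2,6-dimethylbenzene-1,4-diol)
Product: 2 4-[(tert-butyldimethylsilyl)oxy]-2,6-dimethylphenol
Conditions: TBSCl (1.05 equiv), imidazole (2.2 equiv), DMF, 0 °C → rt, N2
Reagents that add atoms: tert-butyldimethylsilyl chloride, CC(C)(C)[Si](C)(C)Cl
Why: Imidazole-mediated O-silylation is selective for the 4-OH because the 1-OH is flanked by two ortho-methyl groups; no stereocentre is formed.

Step 2
Reactants: 2 4-[(tert-butyldimethylsilyl)oxy]-2,6-dimethylphenol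
Product: 3 (2R,4r,6S)-4-[(tert-butyldimethylsilyl)oxy]-2,6-dimethylcyclohexan-1-one (all-cis, meso)
Conditions: H2 (10 bar), 5% Pd/C, cyclohexane, 80 °C; then DBU (5 mol%), CH2Cl2, rt
Reagents that add atoms: none
Why: Heterogeneous Pd-catalysed partial hydrogenation of a phenol stops at the cyclohexanone (the enol tautomerises and the 2,6-disubstituted ketone is not reduced on Pd), hydrogen is delivered syn from one face so the three substituents end up all-cis, and DBU equilibrates any 2,6-trans epimer to the all-equatorial meso ketone.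

Step 3
Reactants: 3 (2R,4r,6S)-4-[(tert-butyldimethylsilyl)oxy]-2,6-dimethylcyclohexan-1-one
Product: 5 (4R,6S)-4-[(tert-butyldimethylsilyl)oxy]-2,2,6-trimethylcyclohexan-1-one, via lithium enolate 4 (not isolated)
Conditions: (S,S)-bis(1-phenylethyl)amine (1.15 equiv), n-BuLi (1.1 equiv), LiCl (0.5 equiv), THF, −78 °C; add 3, −100 → −78 °C; then MeI (3 equiv), DMPU, −78 → −30 °C
Reagents that add atoms: iodomethane, CI
Why: Simpkins-type enantioselective deprotonation of a meso ketone by a C2-symmetric lithium amide followed by C-alkylation of the tetrasubstituted enolate: the (S,S)-base (sense assigned by analogy with 4-tert-butylcyclohexanone, where the (R,R)-base gives the (S)-enol silane) removes the axial α-H of the (R)-configured methine, so the gem-dimethyl carbon is created on the side that makes C4 (the future C3) R, while the untouched C6 stays S and is erased in step 4.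

Step 4
Reactants: 5 (4R,6S)-4-[(tert-butyldimethylsilyl)oxy]-2,2,6-trimethylcyclohexan-1-one
Product: 6 (4R)-4-[(tert-butyldimethylsilyl)oxy]-2,6,6-trimethylcyclohex-1-en-1-yl trifluoromethanesulfonate
Conditions: KHMDS (1.2 equiv), THF, −78 → 0 °C; PhNTf2 (1.2 equiv), −78 → 0 °C; NH4Cl work-up
Reagents that add atoms: N-phenylbis(trifluoromethanesulfonimide), O=S(=O)(N(c1ccccc1)S(=O)(=O)C(F)(F)F)C(F)(F)F
Why: Regiospecific enol triflate formation (the ketone has only one α-H, at C6) by O-sulfonylation of the potassium enolate gives the tetrasubstituted alkenyl triflate; C6 becomes sp2 and C4 (R) is untouched.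

Step 5
Reactants: 7 (E)-3-methylpent-2-en-4-yn-1-ol
Product: 8 (2E,4E)-3-methyl-5-(tributylstannyl)penta-2,4-dien-1-ol
Conditions: Bu3SnH (1.2 equiv), PdCl2(PPh3)2 (2 mol%), THF, 0 °C → rt
Reagents that add atoms: tributyltin hydride, CCCC[SnH](CCCC)CCCC
Why: Pd-catalysed syn-hydrostannation of the terminal alkyne of a 1,3-enyne places tin at the terminus and gives the (E)-vinylstannane (the minor internal regioisomer is removed by chromatography); no stereocentre.

Step 6
Reactants: 8 (2E,4E)-3-methyl-5-(tributylstannyl)penta-2,4-dien-1-ol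
Product: 9 (2E,4E)-3-methyl-5-(tributylstannyl)penta-2,4-dienal
Conditions: MnO2 (15 equiv), CH2Cl2, rt
Reagents that add atoms: none
Why: MnO2 oxidises the allylic alcohol to the enal chemoselectively and leaves the vinylstannane and both E double bonds intact.

Step 7
Reactants: 6 (4R)-4-[(tert-butyldimethylsilyl)oxy]-2,6,6-trimethylcyclohex-1-en-1-yl trifluoromethanesulfonate; 9 (2E,4E)-3-methyl-5-(tributylstannyl)penta-2,4-dienal
Product: 10 (2E,4E)-5-{(4R)-4-[(tert-butyldimethylsilyl)oxy]-2,6,6-trimethylcyclohex-1-en-1-yl}-3-methylpenta-2,4-dienal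
Conditions: Pd2(dba)3 (2.5 mol%), AsPh3 (20 mol%), NMP, 60 °C, Ar, dark
Reagents that add atoms: none
Why: Stille cross-coupling under Farina conditions joins the hindered alkenyl triflate and the (E)-vinylstannane with retention of double-bond geometry, forming the C6–C7 bond; C4 (R) is untouched.

Step 8
Reactants: 11 (2E,4E,6E)-2,7-dimethylocta-2,4,6-trienedial (C10 dialdehyde)
Product: 12 (2E,4E,6E)-2,7-dimethylocta-2,4,6-triene-1,8-diol
Conditions: NaBH4 (1.0 equiv), CeCl3·7H2O (cat.), MeOH/THF, 0 °C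
Reagents that add atoms: none
Why: Luche 1,2-reduction of both enal carbonyls gives the bis-allylic diol without touching the triene geometry.

Step 9
Reactants: 12 (2E,4E,6E)-2,7-dimethylocta-2,4,6-triene-1,8-diol
Product: 13 tetraethyl [(2E,4E,6E)-2,7-dimethylocta-2,4,6-triene-1,8-diyl]bis(phosphonate)
Conditions: ZnI2 (3 equiv), P(OEt)3 (6 equiv), THF, reflux, 16 h
Reagents that add atoms: triethyl phosphite, CCOP(OCC)OCC
Why: ZnI2-mediated direct conversion of allylic alcohols into phosphonates (iodide formation followed by a Michaelis–Arbuzov reaction in the same flask) occurs at the primary termini and keeps the conjugated all-E triene.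

Step 10
Reactants: 13 tetraethyl [(2E,4E,6E)-2,7-dimethylocta-2,4,6-triene-1,8-diyl]bis(phosphonate); 10 (2E,4E)-5-{(4R)-4-[(tert-butyldimethylsilyl)oxy]-2,6,6-trimethylcyclohex-1-en-1-yl}-3-methylpenta-2,4-dienal
Product: 14 diethyl [(2E,4E,6E,8E,10E,12E)-13-{(4R)-4-[(tert-butyldimethylsilyl)oxy]-2,6,6-trimethylcyclohex-1-en-1-yl}-2,7,11-trimethyltrideca-2,4,6,8,10,12-hexaen-1-yl]phosphonate
Conditions: 13 (3 equiv), NaHMDS (1.0 equiv), THF, −78 °C; add 10 (1.0 equiv), −78 → 0 °C; NH4Cl work-up; excess 13 recovered by chromatography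
Reagents that add atoms: none
Why: Horner–Wadsworth–Emmons olefination of the enal with the mono-anion of the symmetric bis-phosphonate (used in excess so that only one end reacts) forms the C11=C12 bond E-selectively.

Step 11
Reactants: 15 (R)-α-ionone, (3E)-4-[(1R)-2,6,6-trimethylcyclohex-2-en-1-yl]but-3-en-2-one
Product: 16 (2E,4E)-3-methyl-5-[(1R)-2,6,6-trimethylcyclohex-2-en-1-yl]penta-2,4-dienenitrile
Conditions: (EtO)2P(O)CH2CN (1.6 equiv), NaH (1.5 equiv), THF, 0 °C → rt; NH4Cl work-up; chromatography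
Reagents that add atoms: diethyl (cyanomethyl)phosphonate, CCOP(=O)(CC#N)OCC
Why: Horner–Wadsworth–Emmons olefination of the methyl ketone gives the dienyl nitrile (9E:9Z about 4:1, the 9E isomer is isolated by chromatography), and the weakly basic phosphonate anion does not epimerise C6' (R).

Step 12
Reactants: 16 (2E,4E)-3-methyl-5-[(1R)-2,6,6-trimethylcyclohex-2-en-1-yl]penta-2,4-dienenitrile
Product: 17 (2E,4E)-3-methyl-5-[(1R)-2,6,6-trimethyl-4-oxocyclohex-2-en-1-yl]penta-2,4-dienenitrile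
Conditions: Rh2(cap)4 (1 mol%), t-BuOOH (70% aq., 5 equiv), 1,2-dichloroethane, 40 °C
Reagents that add atoms: tert-butyl hydroperoxide, CC(C)(C)OO
Why: Rh2(cap)4/t-BuOOH radical allylic oxidation (Doyle) converts the only allylic ring methylene (C3') into the enone under base-free conditions, so the now γ-acidic C6' stereocentre is not epimerised.

Step 13
Reactants: 17 (2E,4E)-3-methyl-5-[(1R)-2,6,6-trimethyl-4-oxocyclohex-2-en-1-yl]penta-2,4-dienenitrile
Product: 18 (2E,4E)-5-[(1R,4R)-4-hydroxy-2,6,6-trimethylcyclohex-2-en-1-yl]-3-methylpenta-2,4-dienenitrile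
Conditions: (S)-2-methyl-CBS-oxazaborolidine (0.2 equiv), catecholborane (1.5 equiv), toluene, −78 °C; aqueous work-up; chromatography
Reagents that add atoms: none
Why: Corey–Bakshi–Shibata reduction: the (S)-oxazaborolidine binds the carbonyl with the alkenyl flank as the large group and delivers hydride 1,2 to give the (R)-allylic alcohol, trans to the C6' side chain, under catalyst control (any cis (4S) epimer is removed by chromatography).

Step 14
Reactants: 18 (2E,4E)-5-[(1R,4R)-4-hydroxy-2,6,6-trimethylcyclohex-2-en-1-yl]-3-methylpenta-2,4-dienenitrile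
Product: 19 (2E,4E)-5-[(1R,4R)-4-hydroxy-2,6,6-trimethylcyclohex-2-en-1-yl]-3-methylpenta-2,4-dienal
Conditions: DIBAL-H (2.5 equiv), CH2Cl2, −78 → −40 °C; aq. Rochelle salt, then wet SiO2, 0 °C
Reagents that add atoms: water, O
Why: DIBAL-H adds once to the nitrile to give an N-aluminio aldimine that is hydrolysed on work-up to the dienal (the hydroxyl is carried as its aluminium alkoxide); both stereocentres and the 9E geometry are untouched.

Step 15
Reactants: 14 diethyl [(2E,4E,6E,8E,10E,12E)-13-{(4R)-4-[(tert-butyldimethylsilyl)oxy]-2,6,6-trimethylcyclohex-1-en-1-yl}-2,7,11-trimethyltrideca-2,4,6,8,10,12-hexaen-1-yl]phosphonate; 19 (2E,4E)-5-[(1R,4R)-4-hydroxy-2,6,6-trimethylcyclohex-2-en-1-yl]-3-methylpenta-2,4-dienal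
Product: 21 lutein [(3R,3'R,6'R)-β,ε-carotene-3,3'-diol], via TBS-lutein 20 (not isolated)
Conditions: 14 (1.15 equiv), NaHMDS (1.1 equiv), THF, −78 °C; add 19, −78 → 0 °C; then TBAF (3 equiv, 1 M in THF), rt, dark; NH4Cl work-up; crystallisation (CH2Cl2/hexane)
Reagents that add atoms: none
Why: Horner–Wadsworth–Emmons olefination of the hydroxy-aldehyde with the pre-formed allylic phosphonate anion forms C11'=C12' E-selectively at low temperature (no epimerisation at C6'), and fluoride then cleaves the silyl ether in the same flask; no stereocentre is formed or inverted.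

Step 16
Reactants: 21 lutein; 22 palmitoyl chloride (hexadecanoyl chloride)
Product: 23 helenien [(3R,3'R,6'R)-β,ε-carotene-3,3'-diyl dipalmitate]
Conditions: 22 (3 equiv), pyridine, DMAP (0.1 equiv), CH2Cl2, 0 °C → rt, Ar, dark
Reagents that add atoms: none
Why: DMAP-catalysed acylation of both secondary alcohols with the acid chloride takes place at oxygen with retention at C3 and C3' and gives the diester.

**Compound list**

1 | 2,6-dimethylhydroquinone | Cc1cc(O)cc(C)c1O | starting material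
2 | 4-[(tert-butyldimethylsilyl)oxy]-2,6-dimethylphenol | Cc1cc(O[Si](C)(C)C(C)(C)C)cc(C)c1O | intermediate
3 | (2R,4r,6S)-4-[(tert-butyldimethylsilyl)oxy]-2,6-dimethylcyclohexan-1-one (all-cis, meso) | C[C@H]1C[C@@H](O[Si](C)(C)C(C)(C)C)C[C@@H](C)C1=O | intermediate
4 | lithium (4R,6S)-4-[(tert-butyldimethylsilyl)oxy]-2,6-dimethylcyclohex-1-en-1-olate (lithium enolate, not isolated) | C[C@H]1C[C@@H](O[Si](C)(C)C(C)(C)C)CC(C)=C1O[Li] | intermediate
5 | (4R,6S)-4-[(tert-butyldimethylsilyl)oxy]-2,2,6-trimethylcyclohexan-1-one | C[C@H]1C[C@@H](O[Si](C)(C)C(C)(C)C)CC(C)(C)C1=O | intermediate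
6 | (4R)-4-[(tert-butyldimethylsilyl)oxy]-2,6,6-trimethylcyclohex-1-en-1-yl trifluoromethanesulfonate | CC1=C(OS(=O)(=O)C(F)(F)F)C(C)(C)C[C@H](O[Si](C)(C)C(C)(C)C)C1 | intermediate
7 | (E)-3-methylpent-2-en-4-yn-1-ol | C#C/C(C)=C/CO | starting material
8 | (2E,4E)-3-methyl-5-(tributylstannyl)penta-2,4-dien-1-ol | OC/C=C(C)/C=C/[Sn](CCCC)(CCCC)CCCC | intermediate
9 | (2E,4E)-3-methyl-5-(tributylstannyl)penta-2,4-dienal | O=C/C=C(C)/C=C/[Sn](CCCC)(CCCC)CCCC | intermediate
10 | (2E,4E)-5-{(4R)-4-[(tert-butyldimethylsilyl)oxy]-2,6,6-trimethylcyclohex-1-en-1-yl}-3-methylpenta-2,4-dienal | O=C/C=C(C)/C=C/C1=C(C)C[C@@H](O[Si](C)(C)C(C)(C)C)CC1(C)C | intermediate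
11 | (2E,4E,6E)-2,7-dimethylocta-2,4,6-trienedial | O=C/C(C)=C/C=C/C=C(C)/C=O | starting material
12 | (2E,4E,6E)-2,7-dimethylocta-2,4,6-triene-1,8-diol | OC/C(C)=C/C=C/C=C(C)/CO | intermediate
13 | tetraethyl [(2E,4E,6E)-2,7-dimethylocta-2,4,6-triene-1,8-diyl]bis(phosphonate) | CCOP(=O)(OCC)C/C(C)=C/C=C/C=C(C)/CP(=O)(OCC)OCC | intermediate
14 | diethyl [(2E,4E,6E,8E,10E,12E)-13-{(4R)-4-[(tert-butyldimethylsilyl)oxy]-2,6,6-trimethylcyclohex-1-en-1-yl}-2,7,11-trimethyltrideca-2,4,6,8,10,12-hexaen-1-yl]phosphonate | CCOP(=O)(OCC)C/C(C)=C/C=C/C=C(C)/C=C/C=C(C)/C=C/C1=C(C)C[C@@H](O[Si](C)(C)C(C)(C)C)CC1(C)C | intermediate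
15 | (R)-α-ionone | CC(=O)/C=C/[C@H]1C(C)=CCCC1(C)C | starting material
16 | (2E,4E)-3-methyl-5-[(1R)-2,6,6-trimethylcyclohex-2-en-1-yl]penta-2,4-dienenitrile | N#C/C=C(C)/C=C/[C@H]1C(C)=CCCC1(C)C | intermediate
17 | (2E,4E)-3-methyl-5-[(1R)-2,6,6-trimethyl-4-oxocyclohex-2-en-1-yl]penta-2,4-dienenitrile | N#C/C=C(C)/C=C/[C@H]1C(C)=CC(=O)CC1(C)C | intermediate
18 | (2E,4E)-5-[(1R,4R)-4-hydroxy-2,6,6-trimethylcyclohex-2-en-1-yl]-3-methylpenta-2,4-dienenitrile | N#C/C=C(C)/C=C/[C@H]1C(C)=C[C@H](O)CC1(C)C | intermediate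
19 | (2E,4E)-5-[(1R,4R)-4-hydroxy-2,6,6-trimethylcyclohex-2-en-1-yl]-3-methylpenta-2,4-dienal | O=C/C=C(C)/C=C/[C@H]1C(C)=C[C@H](O)CC1(C)C | intermediate
20 | (3R,3'R,6'R)-3-[(tert-butyldimethylsilyl)oxy]-β,ε-caroten-3'-ol (TBS-lutein, not isolated) | CC(C)(C)[Si](C)(C)O[C@@H]1CC(C)=C(/C=C/C(C)=C/C=C/C(C)=C/C=C/C=C(C)/C=C/C=C(C)/C=C/[C@H]2C(C)=C[C@H](O)CC2(C)C)C(C)(C)C1 | intermediate
21 | lutein, (3R,3'R,6'R)-β,ε-carotene-3,3'-diol | O[C@@H]1CC(C)=C(/C=C/C(C)=C/C=C/C(C)=C/C=C/C=C(C)/C=C/C=C(C)/C=C/[C@H]2C(C)=C[C@H](O)CC2(C)C)C(C)(C)C1 | intermediate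
22 | palmitoyl chloride | CCCCCCCCCCCCCCCC(=O)Cl | starting material
23 | helenien, (3R,3'R,6'R)-β,ε-carotene-3,3'-diyl dipalmitate | CCCCCCCCCCCCCCCC(=O)O[C@@H]1CC(C)=C(/C=C/C(C)=C/C=C/C(C)=C/C=C/C=C(C)/C=C/C=C(C)/C=C/[C@H]2C(C)=C[C@H](OC(=O)CCCCCCCCCCCCCCC)CC2(C)C)C(C)(C)C1 | target

**Step count and risks**

Total steps: 16. Longest linear sequence: 8 steps (1 → 2 → 3 → 5 → 6 → 10 → 14 → 21 → 23, i.e. steps 1, 2, 3, 4, 7, 10, 15, 16).

The three steps most likely to fail:

Step 3 (desymmetrisation). The enantiomeric excess of lithium-amide deprotonations of this type is typically 85–90%, and the sense of induction rests on analogy. If the sense proves opposite, the (R,R)-amine is used instead. Any (3S) material would show up as a diastereomer of lutein and is removed when 21 is crystallised. The fallback gives up reagent-controlled desymmetrisation for a classical resolution. It sets out from 3 and comes back at 5. Achiral LDA/MeI gives racemic cis-4-[(tert-butyldimethylsilyl)oxy]-2,2,6-trimethylcyclohexan-1-one F1. TBAF then gives racemic cis-4-hydroxy-2,2,6-trimethylcyclohexan-1-one F2. DCC/DMAP esterification with (S)-2-methoxy-2-phenylacetic acid gives two diastereomeric esters, (1R,3S)-3,5,5-trimethyl-4-oxocyclohexyl (S)-2-methoxy-2-phenylacetate F3 and its (1S,3R) diastereomer F4. These are separated by chromatography or crystallisation and assigned by the O-methylmandelate NMR model. K2CO3/MeOH releases (4R,6S)-4-hydroxy-2,2,6-trimethylcyclohexan-1-one F5 from F3, and TBSCl/imidazole returns 5. Any epimerisation at C6 is harmless because C6 becomes sp2 in step 4.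

Step 2 (partial hydrogenation). Over-reduction to the cyclohexanol or hydrogenolysis of the C–OSi bond on Pd could erode the yield. The fallback separates ring saturation from the oxidation level. It sets out from 2 and comes back at 3. Exhaustive hydrogenation over 5% Rh/Al2O3 (H2 60 bar, i-PrOH, 60 °C; Rh does not cleave C–O bonds) gives all-cis-4-[(tert-butyldimethylsilyl)oxy]-2,6-dimethylcyclohexan-1-ol F6. Dess–Martin periodinane then oxidises the hindered alcohol to the ketone, and the DBU treatment of step 2 delivers 3.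

Step 9 (direct bis-phosphonylation). The Lewis-acidic, hot conditions may ionise or isomerise the doubly allylic triene diol. The fallback goes through a discrete halide. It sets out from 12 and comes back at 13. PBr3 (Et2O, cat. pyridine, −10 °C) gives (2E,4E,6E)-1,8-dibromo-2,7-dimethylocta-2,4,6-triene F7, which is used at once in a Michaelis–Arbuzov reaction with neat P(OEt)3 at 110 °C to give 13.

**Further compounds**

F1 | step 3 | racemic cis-4-[(tert-butyldimethylsilyl)oxy]-2,2,6-trimethylcyclohexan-1-one | C[C@H]1C[C@@H](O[Si](C)(C)C(C)(C)C)CC(C)(C)C1=O.C[C@@H]1C[C@H](O[Si](C)(C)C(C)(C)C)CC(C)(C)C1=O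
F2 | step 3 | racemic cis-4-hydroxy-2,2,6-trimethylcyclohexan-1-one | C[C@H]1C[C@@H](O)CC(C)(C)C1=O.C[C@@H]1C[C@H](O)CC(C)(C)C1=O
F3 | step 3 | (1R,3S)-3,5,5-trimethyl-4-oxocyclohexyl (S)-2-methoxy-2-phenylacetate | C[C@H]1C[C@@H](OC(=O)[C@@H](OC)c2ccccc2)CC(C)(C)C1=O
F4 | step 3 | (1S,3R)-3,5,5-trimethyl-4-oxocyclohexyl (S)-2-methoxy-2-phenylacetate | C[C@@H]1C[C@H](OC(=O)[C@@H](OC)c2ccccc2)CC(C)(C)C1=O
F5 | step 3 | (4R,6S)-4-hydroxy-2,2,6-trimethylcyclohexan-1-one | C[C@H]1C[C@@H](O)CC(C)(C)C1=O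
F6 | step 2 | all-cis-4-[(tert-butyldimethylsilyl)oxy]-2,6-dimethylcyclohexan-1-ol | C[C@H]1C[C@@H](O[Si](C)(C)C(C)(C)C)C[C@@H](C)[C@H]1O
F7 | step 9 | (2E,4E,6E)-1,8-dibromo-2,7-dimethylocta-2,4,6-triene | BrC/C(C)=C/C=C/C=C(C)/CBr
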